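The route rests on cutting the benzylic bond between C2 of pyranone ring C and C1' of ring B. At the chromone oxidation level, C2 is the β-carbon of the vinylogous ester C2=C3–C4=O. A rhodium-catalysed asymmetric 1,4-addition of the complete diprenylated ring B boronic acid therefore forms this bond, sets the only stereocentre (2S) under ligand control and lowers ring C to the chromanone level in one operation. Both precursors are flat and achiral: O-silylated 7-hydroxychromone and 4-methoxy-3,5-diprenylphenylboronic acid. The latter is made in two steps by double Stille prenylation and sterically directed C–H borylation. Buffered fluoride in the same flask frees the 7-OH.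

Key step: step 4

Assumption: the sense of induction of (S)-MeO-F12-BIPHEP, (S)-6,6'-dimethoxy-2,2'-bis[bis(3,4,5-trifluorophenyl)phosphino]-1,1'-biphenyl, is taken from the (S)-biaryl diphosphine/cyclic enone model; should it prove the reverse, the (R)-ligand is used in the same way.

Step 1
Reactants: 1 2,6-dibromoanisole; 2 tributyl(3-methylbut-2-en-1-yl)stannane (2.4 equiv)
Product: 3 2-methoxy-1,3-bis(3-methylbut-2-en-1-yl)benzene (2,6-diprenylanisole)
Conditions: Pd(PPh3)4 (5 mol%), DMF, 100 °C
Reagents that add atoms: none
Why: Double Stille coupling, in which each C–Br bond adds oxidatively to zerovalent palladium, the allylic stannane transmetalates and reductive elimination at the unhindered CH2 terminus of the prenyl-palladium unit should give the linear prenyl arene at both positions, with no stereocentre formed.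

Step 2
Reactants: 3 2,6-diprenylanisole
Product: 5 [4-methoxy-3,5-bis(3-methylbut-2-en-1-yl)phenyl]boronic acid, via pinacol boronate 4 (not isolated)
Conditions: [Ir(OMe)(cod)]2 (1.5 mol%), dtbpy (3 mol%), B2pin2 (1.0 equiv), THF, 65 °C; then NaIO4 (3 equiv), NH4OAc (3 equiv), THF/H2O, 25 °C
Reagents that add atoms: bis(pinacolato)diboron CC1(C)OB(OC1(C)C)B1OC(C)(C)C(C)(C)O1; water O
Why: Iridium-catalysed aromatic C–H borylation is governed by sterics and C4 is the only ring C–H of 3 without an ortho substituent, the crowded iridium tris(boryl) catalyst should leave the trisubstituted alkenes alone, and periodate then drains the hydrolysis equilibrium by cleaving pinacol to acetone (known one-pot arene-to-boronic-acid sequence) without touching alkenes, with no stereocentre formed.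

Step 3
Reactants: 6 7-hydroxy-4H-chromen-4-one (7-hydroxychromone)
Product: 7 7-(tert-butyldimethylsilyloxy)-4H-chromen-4-one
Conditions: TBSCl (1.2 equiv), imidazole (2 equiv), DMF, 25 °C
Reagents that add atoms: tert-butyldimethylsilyl chloride CC(C)(C)[Si](C)(C)Cl
Why: Standard imidazole-promoted silyl ether formation at the acidic 7-OH, which makes the acceptor soluble in toluene and prevents a deactivating phenoxide from forming in the key step, with no stereocentre formed.

Step 4
Reactants: 5 [4-methoxy-3,5-bis(3-methylbut-2-en-1-yl)phenyl]boronic acid (1.3 equiv); 7 7-(tert-butyldimethylsilyloxy)-4H-chromen-4-one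
Product: 9 (S)-7-hydroxy-2-[4-methoxy-3,5-bis(3-methylbut-2-en-1-yl)phenyl]chroman-4-one (target), via silyl ether 8 (not isolated)
Conditions: [Rh(OH)((S)-MeO-F12-BIPHEP)]2 (1.5 mol%), toluene/H2O 20:1, 25 °C; then THF, TBAF/AcOH 1:1 (3 equiv), 0 °C
Reagents that add atoms: none
Why: Hayashi–Miyaura reaction on a chromone: the hydroxo-rhodium complex transmetalates with 5 to an aryl-rhodium species, the C2=C3 bond of 7 coordinates and inserts syn so that the aryl group goes to the β-carbon C2, and the oxa-π-allyl rhodium enolate is protonated by water, which returns Rh–OH and gives 8. Rhodium/chiral diphosphine 1,4-addition of arylboronic acids to 4-chromones, oxygenated ring A examples included, is the direct known reaction type, and the electron-poor diphosphine is chosen because it speeds insertion into this weakly electrophilic vinylogous ester at room temperature. No ring is closed; ring C is only taken from the chromone to the chromanone level. The new stereocentre C2 is controlled by the twofold-symmetric (S)-biaryl diphosphine, whose blocked quadrants let the flat chromone bind through one face only, the same face as in the (S)-selective arylation of cyclohexenone, which maps onto 2S here. The step needs 1,4- over 1,2-addition and no second arylation at the ketone of 8, secured by the small excess of 5, short time and mild temperature, and it needs untouched prenyl groups, which should hold because aryl-rhodium does not insert into isolated trisubstituted alkenes and the prenyl groups sit meta to boron, away from the reacting carbon. Acetic-acid-buffered fluoride then cleaves the labile aryl silyl ether at 0 °C without the free base that would racemise C2 by retro-oxa-Michael opening.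

Compound list
1 | 2,6-dibromoanisole | COc1c(Br)cccc1Br | starting material
2 | tributyl(3-methylbut-2-en-1-yl)stannane | CCCC[Sn](CCCC)(CCCC)CC=C(C)C | starting material
3 | 2-methoxy-1,3-bis(3-methylbut-2-en-1-yl)benzene | COc1c(CC=C(C)C)cccc1CC=C(C)C | intermediate
4 | 2-[4-methoxy-3,5-bis(3-methylbut-2-en-1-yl)phenyl]-4,4,5,5-tetramethyl-1,3,2-dioxaborolane | COc1c(CC=C(C)C)cc(B2OC(C)(C)C(C)(C)O2)cc1CC=C(C)C | intermediate
5 | [4-methoxy-3,5-bis(3-methylbut-2-en-1-yl)phenyl]boronic acid | COc1c(CC=C(C)C)cc(B(O)O)cc1CC=C(C)C | intermediate
6 | 7-hydroxy-4H-chromen-4-one | O=c1ccoc2cc(O)ccc12 | starting material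
7 | 7-(tert-butyldimethylsilyloxy)-4H-chromen-4-one | CC(C)(C)[Si](C)(C)Oc1ccc2c(=O)ccoc2c1 | intermediate
8 | (S)-7-(tert-butyldimethylsilyloxy)-2-[4-methoxy-3,5-bis(3-methylbut-2-en-1-yl)phenyl]chroman-4-one | COc1c(CC=C(C)C)cc([C@@H]2CC(=O)c3ccc(O[Si](C)(C)C(C)(C)C)cc3O2)cc1CC=C(C)C | intermediate
9 | (S)-7-hydroxy-2-[4-methoxy-3,5-bis(3-methylbut-2-en-1-yl)phenyl]chroman-4-one | COc1c(CC=C(C)C)cc([C@@H]2CC(=O)c3ccc(O)cc3O2)cc1CC=C(C)C | target

Total step count: 4. Longest linear sequence: 3 (steps 1, 2 and 4).

Steps most likely to fail

Step 4.
- **What may go wrong.** Insertion into the electron-rich 7-silyloxychromone may be slow, so that protodeboronation of 5 outruns C–C bond formation. Facial selectivity may also erode, for instance through β-elimination of the ring oxygen from the rhodium enolate followed by unselective re-closure.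
- **Fallback.** It separates bond formation from stereocontrol and sets out from 5 and 7. The much more active achiral diene complex [Rh(OH)(cod)]2 in dioxane/H2O at 40 °C should give the racemic 7-silyloxyflavanone F1. This is then submitted to a kinetic resolution by asymmetric transfer hydrogenation with Cp*RhCl[(R,R)-TsDPEN] and HCO2H/Et3N in EtOAc at 25 °C, stopped near half conversion.
- **Expected outcome.** The (R)-enantiomer should be reduced faster, because the 4R-selective hydride delivery matches the approach that gives the cis alcohol. This yields the (2R,4R)-cis-flavan-4-ol F2, which is removed by chromatography. The unreacted (S)-ketone is 8, where the route is rejoined for the buffered desilylation of step 4.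

Step 2.
- **What may go wrong.** Hydroboration or vinylic borylation of the prenyl alkenes by the iridium/pinacolborane system may compete with arene borylation.
- **Fallback.** It reverses the order of events so that no alkene is present during C–H activation, and it sets out from 1. Iridium-catalysed borylation of 1 under the same catalyst system should give the 3,5-dibromo-4-methoxyphenyl pinacol boronate F3, again at the only unhindered C–H.
- **Return to the route.** A base-free double Stille coupling of F3 with 2 (Pd(PPh3)4, DMF, 100 °C) follows. The boronate should stay a spectator because no base activates it. This leads to 4, where the route is rejoined for the periodate cleavage to 5.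

Step 1.
- **What may go wrong.** Regiocontrol may be lost in the allyl transfer, with bond formation at the tertiary terminus. The second coupling may also stall next to the now flanked methoxy group.
- **Fallback.** It removes the regiochemical question by transferring a symmetrical allyl group and building the trisubstituted alkene afterwards, and it sets out from 1. Double Stille coupling with allyltributylstannane (Pd(PPh3)4, DMF, 90 °C) should give 2,6-diallylanisole F4.
- **Return to the route.** Twofold olefin cross-metathesis with excess 2-methyl-2-butene (second-generation Grubbs catalyst, CH2Cl2, 40 °C) should convert F4 into 3, where the route is rejoined.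

Further compounds
F1 | step 4 | racemic 7-(tert-butyldimethylsilyloxy)-2-[4-methoxy-3,5-bis(3-methylbut-2-en-1-yl)phenyl]chroman-4-one | COc1c(CC=C(C)C)cc(C2CC(=O)c3ccc(O[Si](C)(C)C(C)(C)C)cc3O2)cc1CC=C(C)C
F2 | step 4 | (2R,4R)-7-(tert-butyldimethylsilyloxy)-2-[4-methoxy-3,5-bis(3-methylbut-2-en-1-yl)phenyl]chroman-4-ol (2,4-cis) | COc1c(CC=C(C)C)cc([C@H]2C[C@@H](O)c3ccc(O[Si](C)(C)C(C)(C)C)cc3O2)cc1CC=C(C)C
F3 | step 2 | 2-(3,5-dibromo-4-methoxyphenyl)-4,4,5,5-tetramethyl-1,3,2-dioxaborolane | COc1c(Br)cc(B2OC(C)(C)C(C)(C)O2)cc1Br
F4 | step 1 | 2-methoxy-1,3-di(prop-2-en-1-yl)benzene (2,6-diallylanisole) | COc1c(CC=C)cccc1CC=C
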